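The route rests on cutting the ring O–C4 bond of the lactone (C1 carbonyl, C2 alkylidene carbon, C3 stereocentre, C4 ring OCH2, C7 vinylic CH, C7' benzylic CH2). C3 carries two methylene arms, C4 and C7', so it is hidden as C3 of an achiral oxetane in which these are the enantiotopic ring carbons. A chiral phosphoric acid should direct the ester carbonyl oxygen onto one of them: in one operation the lactone ring closes, C3 is set, isobutene leaves and the CH2OH arm that becomes C7' is freed. The precursor is a tert-butyl (E)-2-(oxetan-3-yl)cinnamate with the silylated syringyl ring on C7.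

Key step: step 6

Remarks on the chemistry
- Catalyst: the sense of induction of the phosphoric acid with this nucleophile cannot be predicted with confidence; the enantiomer that gives the drawn lactone is meant, and a first run would identify it.
- Structure check: the hydroxymethyl lactone is (S) and the target is (R) although the arrangement at C3 is the same. The letter changes only because CH2OH ranks above C2 whereas CH2Ar ranks below it; the iodide, the organozinc and the silylated target are (R).
- Precursor design: the tert-butyl ester is kept, because a free acid would lactonise onto the oxetane without the catalyst and give racemate, and a methyl ester has no clean exit from the oxocarbenium ion. The phenol is carried as its TBS ether so that no O–H competes for the phosphate or later quenches the organozinc. The E geometry is installed before the key step, which does not touch it.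

Step 1
Reactants: 1 oxetan-3-one; 2 tert-butyl diethylphosphonoacetate
Product: 4 tert-butyl 2-(oxetan-3-ylidene)acetate, via sodium phosphonate carbanion 3 (not isolated)
Conditions: NaH, THF, 0 °C to rt
Reagents that add atoms: none
Why: Horner–Wadsworth–Emmons olefination of the unhindered, symmetric ketone by the stabilised phosphonate carbanion is a standard entry to oxetan-3-ylidene acetates, and the symmetry of the ketone makes alkene geometry irrelevant.

Step 2
Reactants: 4 tert-butyl 2-(oxetan-3-ylidene)acetate
Product: 5 tert-butyl 2-(oxetan-3-yl)acetate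
Conditions: H2 (1 atm), Pd/C (10 wt% Pd on carbon), EtOAc, rt
Reagents that add atoms: none
Why: Heterogeneous catalytic hydrogenation should saturate the strained exocyclic enoate under neutral conditions that leave the oxetane and the tert-butyl ester intact.

Step 3
Reactants: 6 syringaldehyde (4-hydroxy-3,5-dimethoxybenzaldehyde)
Product: 7 4-(tert-butyldimethylsilyloxy)-3,5-dimethoxybenzaldehyde
Conditions: TBSCl, imidazole, DMF, rt
Reagents that add atoms: tert-butyldimethylsilyl chloride (TBSCl), CC(C)(C)[Si](C)(C)Cl
Why: Imidazole-promoted silylation of the phenol (silyl ether formation) should give an aryl silyl ether that the two flanking methoxy groups shield from base in the later steps.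

Step 4
Reactants: 5 tert-butyl 2-(oxetan-3-yl)acetate; 7 4-(tert-butyldimethylsilyloxy)-3,5-dimethoxybenzaldehyde
Product: 9 tert-butyl 3-[4-(tert-butyldimethylsilyloxy)-3,5-dimethoxyphenyl]-3-hydroxy-2-(oxetan-3-yl)propanoate (mixture of diastereomers, each racemic), via lithium ester enolate 8 (not isolated)
Conditions: LiN(iPr)2, THF, −78 °C; then 7, −78 °C; aq. NH4Cl
Reagents that add atoms: none
Why: Aldol addition of the lithium enolate of a tert-butyl ester, which does not self-condense at −78 °C, to a non-enolisable aryl aldehyde should be clean, and the two uncontrolled stereocentres are both erased in step 5.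

Step 5
Reactants: 9 tert-butyl 3-[4-(tert-butyldimethylsilyloxy)-3,5-dimethoxyphenyl]-3-hydroxy-2-(oxetan-3-yl)propanoate
Product: 11 tert-butyl (E)-3-[4-(tert-butyldimethylsilyloxy)-3,5-dimethoxyphenyl]-2-(oxetan-3-yl)acrylate (achiral; aryl trans to the ester), via benzylic mesylate 10 (not isolated)
Conditions: MsCl, Et3N, CH2Cl2, 0 °C; then DBU, 0 °C to rt
Reagents that add atoms: none
Why: Mesylation followed by DBU-induced E1cB elimination through the ester enolate should give the conjugated acrylate from both aldol diastereomers, with the E isomer favoured because the aryl group avoids the planar C(O)OtBu unit in the enolate-like transition state.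

Step 6
Reactants: 11 tert-butyl (E)-3-[4-(tert-butyldimethylsilyloxy)-3,5-dimethoxyphenyl]-2-(oxetan-3-yl)acrylate
Product: 13 (S,E)-3-[4-(tert-butyldimethylsilyloxy)-3,5-dimethoxybenzylidene]-4-(hydroxymethyl)dihydrofuran-2(3H)-one, via tert-butoxy oxocarbenium ion 12 (not isolated)
Conditions: 3,3'-bis(2,4,6-triisopropylphenyl)-1,1'-binaphthyl-2,2'-diyl hydrogen phosphate (10 mol%, the enantiomer that gives (S)-13), PhMe (0.05 M), 40 °C
Reagents that add atoms: none
Why: Proposed new method: the acid hydrogen-bonds to the oxetane oxygen, the carbonyl oxygen of the tert-butyl ester attacks one ring CH2 from the back in an SN2 sense to give the ion-paired tert-butoxy oxocarbenium ion 12, and loss of isobutene from 12 hands the proton back to the phosphate and makes the closure irreversible. The closest known reaction type is the chiral phosphoric acid-catalysed intramolecular desymmetrisation of 3-substituted oxetanes by tethered O–H nucleophiles, combined with the familiar lactonisation of tert-butyl esters onto activated electrophiles (as in iodolactonisation); new here is an ester carbonyl as the tethered nucleophile for the oxetane. The lactone ring (O, C1, C2, C3, C4) closes in a 5-exo-tet mode, the breaking C4–O(oxetane) bond lying outside the new ring. C3 is controlled by the catalyst alone: no bond to C3 changes, and the chiral phosphate pocket decides which of the two enantiotopic CH2–O bonds is opened, that is, which arm becomes C4 and which is left as CH2OH. The step needs enantiotopic-group selectivity and must leave the E alkene, the aryl silyl ether and the allylic C3–H alone; the sp2 C2 holds ester and oxetane on one carbon so that only the five-membered closure is within reach, the electron-rich cinnamate raises the nucleophilicity of the carbonyl oxygen, and the absence of any O–H group in 11 rules out an uncatalysed racemic background. Because only a weak acid is present, alkene migration into the ring is not expected, and exchange of the two arms of 13 by translactonisation would have to pass through a strained 2,6-dioxabicyclo[2.2.1]heptane hemiorthoester.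

Step 7
Reactants: 13 (S,E)-3-[4-(tert-butyldimethylsilyloxy)-3,5-dimethoxybenzylidene]-4-(hydroxymethyl)dihydrofuran-2(3H)-one
Product: 14 (R,E)-3-[4-(tert-butyldimethylsilyloxy)-3,5-dimethoxybenzylidene]-4-(iodomethyl)dihydrofuran-2(3H)-one
Conditions: PPh3, I2, imidazole, CH2Cl2, 0 °C to rt
Reagents that add atoms: iodine, II
Why: Appel-type iodination should convert the primary alcohol into the iodide by SN2 at C7' under near-neutral conditions, so that C3, the lactone, the E alkene and the aryl silyl ether are untouched.

Step 8
Reactants: 14 (R,E)-3-[4-(tert-butyldimethylsilyloxy)-3,5-dimethoxybenzylidene]-4-(iodomethyl)dihydrofuran-2(3H)-one; 15 5-bromo-1,2,3-trimethoxybenzene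
Product: 17 (R,E)-3-[4-(tert-butyldimethylsilyloxy)-3,5-dimethoxybenzylidene]-4-(3,4,5-trimethoxybenzyl)dihydrofuran-2(3H)-one, via alkylzinc iodide 16 (not isolated)
Conditions: Zn dust (activated with cat. I2), DMF, rt; then 15, Pd(OAc)2 (5 mol%), SPhos (2-dicyclohexylphosphino-2',6'-dimethoxybiphenyl, 10 mol%), rt to 40 °C
Reagents that add atoms: none
Why: Direct zinc insertion into the primary C–I bond should give an alkylzinc iodide that tolerates the lactone, the enoate and the silyl ether, and Negishi coupling at SPhos-ligated zerovalent palladium (formed in the flask from Pd(OAc)2) should join C7' to the aryl ring faster than beta-hydride elimination, with C3 not involved.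

Step 9
Reactants: 17 (R,E)-3-[4-(tert-butyldimethylsilyloxy)-3,5-dimethoxybenzylidene]-4-(3,4,5-trimethoxybenzyl)dihydrofuran-2(3H)-one
Product: 18 (R,E)-3-(4-hydroxy-3,5-dimethoxybenzylidene)-4-(3,4,5-trimethoxybenzyl)dihydrofuran-2(3H)-one (target)
Conditions: Bu4NF, AcOH (1:1), THF, 0 °C
Reagents that add atoms: none
Why: Fluoride-induced desilylation of the aryl silyl ether, buffered with acetic acid so that the liberated phenoxide is protonated at once, should free the phenol without exposing the E alkene or the allylic C3–H to base.

Compound list
1 | oxetan-3-one | O=C1COC1 | starting material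
2 | tert-butyl diethylphosphonoacetate | CCOP(=O)(OCC)CC(=O)OC(C)(C)C | starting material
3 | sodium salt of the carbanion of tert-butyl diethylphosphonoacetate (formed in the flask) | [Na+].CCOP(=O)(OCC)[CH-]C(=O)OC(C)(C)C | intermediate
4 | tert-butyl 2-(oxetan-3-ylidene)acetate | CC(C)(C)OC(=O)C=C1COC1 | intermediate
5 | tert-butyl 2-(oxetan-3-yl)acetate | CC(C)(C)OC(=O)CC1COC1 | intermediate
6 | syringaldehyde | COc1cc(C=O)cc(OC)c1O | starting material
7 | 4-(tert-butyldimethylsilyloxy)-3,5-dimethoxybenzaldehyde | COc1cc(C=O)cc(OC)c1O[Si](C)(C)C(C)(C)C | intermediate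
8 | lithium enolate of 5, lithium 1-tert-butoxy-2-(oxetan-3-yl)ethen-1-olate (formed in the flask) | CC(C)(C)OC(O[Li])=CC1COC1 | intermediate
9 | tert-butyl 3-[4-(tert-butyldimethylsilyloxy)-3,5-dimethoxyphenyl]-3-hydroxy-2-(oxetan-3-yl)propanoate (diastereomer mixture, racemic) | CC(C)(C)OC(=O)C(C1COC1)C(O)c1cc(OC)c(O[Si](C)(C)C(C)(C)C)c(OC)c1 | intermediate
10 | tert-butyl 3-[4-(tert-butyldimethylsilyloxy)-3,5-dimethoxyphenyl]-3-(methanesulfonyloxy)-2-(oxetan-3-yl)propanoate (formed in the flask) | CC(C)(C)OC(=O)C(C1COC1)C(OS(C)(=O)=O)c1cc(OC)c(O[Si](C)(C)C(C)(C)C)c(OC)c1 | intermediate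
11 | tert-butyl (E)-3-[4-(tert-butyldimethylsilyloxy)-3,5-dimethoxyphenyl]-2-(oxetan-3-yl)acrylate | CC(C)(C)OC(=O)/C(=C/c1cc(OC)c(O[Si](C)(C)C(C)(C)C)c(OC)c1)C1COC1 | intermediate
12 | (S,E)-2-tert-butoxy-3-[4-(tert-butyldimethylsilyloxy)-3,5-dimethoxybenzylidene]-4-(hydroxymethyl)-4,5-dihydro-3H-furan-1-ium, paired with the chiral phosphate (formed in the flask) | COc1cc(/C=C2/C(OC(C)(C)C)=[O+]C[C@@H]2CO)cc(OC)c1O[Si](C)(C)C(C)(C)C | intermediate
13 | (S,E)-3-[4-(tert-butyldimethylsilyloxy)-3,5-dimethoxybenzylidene]-4-(hydroxymethyl)dihydrofuran-2(3H)-one | COc1cc(/C=C2/C(=O)OC[C@@H]2CO)cc(OC)c1O[Si](C)(C)C(C)(C)C | intermediate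
14 | (R,E)-3-[4-(tert-butyldimethylsilyloxy)-3,5-dimethoxybenzylidene]-4-(iodomethyl)dihydrofuran-2(3H)-one | COc1cc(/C=C2/C(=O)OC[C@@H]2CI)cc(OC)c1O[Si](C)(C)C(C)(C)C | intermediate
15 | 5-bromo-1,2,3-trimethoxybenzene | COc1cc(Br)cc(OC)c1OC | starting material
16 | {[(R,E)-4-[4-(tert-butyldimethylsilyloxy)-3,5-dimethoxybenzylidene]-5-oxotetrahydrofuran-3-yl]methyl}zinc iodide (formed in the flask) | COc1cc(/C=C2/C(=O)OC[C@@H]2C[Zn]I)cc(OC)c1O[Si](C)(C)C(C)(C)C | intermediate
17 | (R,E)-3-[4-(tert-butyldimethylsilyloxy)-3,5-dimethoxybenzylidene]-4-(3,4,5-trimethoxybenzyl)dihydrofuran-2(3H)-one | COc1cc(/C=C2/C(=O)OC[C@@H]2Cc2cc(OC)c(OC)c(OC)c2)cc(OC)c1O[Si](C)(C)C(C)(C)C | intermediate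
18 | (R,E)-3-(4-hydroxy-3,5-dimethoxybenzylidene)-4-(3,4,5-trimethoxybenzyl)dihydrofuran-2(3H)-one | COc1cc(/C=C2/C(=O)OC[C@@H]2Cc2cc(OC)c(OC)c(OC)c2)cc(OC)c1O | target

Total step count: 9
Longest linear sequence: 8 steps (1, 2, 4, 5, 6, 7, 8, 9 from oxetan-3-one); step 3 is a one-step side branch.

Steps most likely to fail

1. Step 6 (new method).
- What may go wrong: the ester carbonyl may be too weak a nucleophile for the acid-activated oxetane, so the ring stays closed. The two enantiotopic CH2–O bonds may be poorly discriminated. The liberated alcohol may add to a second oxetane.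
- Fallback, known chemistry, setting out from 11 and rejoining the route at 14:
 - Enantioselective chloride opening of the 3-substituted oxetane under the same class of chiral phosphoric acid, with slow release of HCl from Me3SiCl and wet molecular sieves. The acid enantiomer is chosen so that chloride enters the methylene that becomes C7'. This should give tert-butyl (E)-2-[(R)-1-chloro-3-hydroxypropan-2-yl]-3-[4-(tert-butyldimethylsilyloxy)-3,5-dimethoxyphenyl]acrylate F1.
 - Catalytic TsOH in warm toluene should close the free hydroxyl arm onto the tert-butyl ester, with loss of isobutene and water, to give (R,E)-3-[4-(tert-butyldimethylsilyloxy)-3,5-dimethoxybenzylidene]-4-(chloromethyl)dihydrofuran-2(3H)-one F2.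
 - Finkelstein exchange (NaI, butanone, 70 °C) should then give iodide 14, so that step 7 is no longer needed.

2. Step 8.
- What may go wrong: during zinc insertion the primary radical may close onto C2 (3-exo, giving a benzylic radical) and reopen with skeletal rearrangement. The alkylpalladium intermediate may lose a beta-hydride from C3 before reductive elimination. The organozinc may be protonated.
- Fallback with reversed polarity, setting out from 13 and rejoining at 17:
 - Triflation (Tf2O, 2,6-lutidine, CH2Cl2, −78 °C) should give [(R,E)-4-[4-(tert-butyldimethylsilyloxy)-3,5-dimethoxybenzylidene]-5-oxotetrahydrofuran-3-yl]methyl trifluoromethanesulfonate F3, which is used at once.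
 - Slow addition of (3,4,5-trimethoxyphenyl)magnesium bromide F4 (from 15 and Mg turnings in THF) with catalytic CuBr·SMe2 at −78 °C should displace the triflate in an SN2-type coupling and give 17. This avoids both an alkyl radical and an alkylpalladium species, and the cold, weakly basic organocopper should leave the lactone and C3–H alone.

3. Step 5.
- What may go wrong: loss of geometric control in the elimination, so that the Z acrylate forms beside the E isomer, or ionisation of the electron-rich benzylic sulfonate with side reactions.
- Fallback that fixes the geometry by a stereoretentive coupling, setting out from 7 and rejoining at 11 (steps 4 and 5 are bypassed):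
 - Wittig olefination of 7 with the stabilised ylide tert-butyl 2-bromo-2-(triphenylphosphoranylidene)acetate should give tert-butyl (Z)-2-bromo-3-[4-(tert-butyldimethylsilyloxy)-3,5-dimethoxyphenyl]acrylate F5, in which the aryl group is trans to the ester.
 - Negishi coupling with oxetan-3-ylzinc iodide F6 (from 3-iodooxetane, Zn dust and LiCl in THF) under Pd(OAc)2 and CPhos (2-dicyclohexylphosphino-2',6'-bis(dimethylamino)biphenyl) should replace bromine by the oxetane with retention of alkene geometry and give 11.

Further compounds
F1 | step 6 | tert-butyl (E)-2-[(R)-1-chloro-3-hydroxypropan-2-yl]-3-[4-(tert-butyldimethylsilyloxy)-3,5-dimethoxyphenyl]acrylate | OC[C@@H](/C(=C\c1cc(OC)c(O[Si](C)(C)C(C)(C)C)c(OC)c1)C(=O)OC(C)(C)C)CCl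
F2 | step 6 | (R,E)-3-[4-(tert-butyldimethylsilyloxy)-3,5-dimethoxybenzylidene]-4-(chloromethyl)dihydrofuran-2(3H)-one | COc1cc(/C=C2/C(=O)OC[C@@H]2CCl)cc(OC)c1O[Si](C)(C)C(C)(C)C
F3 | step 8 | [(R,E)-4-[4-(tert-butyldimethylsilyloxy)-3,5-dimethoxybenzylidene]-5-oxotetrahydrofuran-3-yl]methyl trifluoromethanesulfonate | COc1cc(/C=C2/C(=O)OC[C@@H]2COS(=O)(=O)C(F)(F)F)cc(OC)c1O[Si](C)(C)C(C)(C)C
F4 | step 8 | (3,4,5-trimethoxyphenyl)magnesium bromide | COc1cc([Mg]Br)cc(OC)c1OC
F5 | step 5 | tert-butyl (Z)-2-bromo-3-[4-(tert-butyldimethylsilyloxy)-3,5-dimethoxyphenyl]acrylate | CC(C)(C)OC(=O)/C(Br)=C/c1cc(OC)c(O[Si](C)(C)C(C)(C)C)c(OC)c1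
F6 | step 5 | oxetan-3-ylzinc iodide | I[Zn]C1COC1
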